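**Plan**
- Labels: ring A is the central ring (C1 butyryl, C2/C4/C6 OH, C3/C5 bridge CH2); rings B are the two identical outer rings (C1' bridge CH2, C2'/C4' OH, C3' butyryl, C5' CH3, C6' OCH3).
- Enabling feature: the oxygens at C2 and C6 of ring A and at C2' and C4' of both rings B each sit ortho to a butyryl carbonyl (C1 or C3'), and in the hexadeoxy precursor these six carbons carry the only aromatic hydrogens.
- Retrosynthesis: the C4 acetate is removed last; the six ortho aryl C–O bonds are cut next, in one operation; then the two CH2–C1' bonds, the two ring A–CH2 bonds (two molecules of formaldehyde) and the ring B–acyl bond (butyryl chloride).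
- Forward: no ring is formed; 4-hydroxybutyrophenone is bis-hydroxymethylated, 2-methylanisole is butyrylated, the diol is joined to two such ketones, the C4 phenol is acetylated, six C–H bonds are hydroxylated, and the acetate is cleaved.
- Stereochemistry: the target has no stereocentre and no configured double bond, so nothing has to be set.

Key step: step 5

Remark: the six phenolic oxygens introduced in step 5 are counted as coming from trifluoroacetoxy groups of six molecules of PhI(OCOCF3)2, which exchange freely with the CF3CO2H medium; step 1 consumes two molecules of formaldehyde and step 3 two molecules of ketone 6 per molecule of product.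

**Step 1**
Reactants: 1 4-hydroxybutyrophenone; 2 formaldehyde (two molecules incorporated)
Product: 3 1-[4-hydroxy-3,5-bis(hydroxymethyl)phenyl]butan-1-one
Conditions: 37% aq. CH2O (6 equiv), NaOH (1.1 equiv), H2O, 45 °C, 48 h; then AcOH, 0 °C
Reagents that add atoms: none
Why: Lederer–Manasse hydroxymethylation, in which the phenoxide adds one molecule of formaldehyde at each of its two free ortho carbons (para is blocked by the acyl group), while the ketone alpha-CH2 is poorly acidic because the carbonyl is conjugated with the para phenoxide.

**Step 2**
Reactants: 4 2-methylanisole; 5 butyryl chloride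
Product: 6 1-(4-methoxy-3-methylphenyl)butan-1-one
Conditions: AlCl3 (1.2 equiv), CH2Cl2, 0 °C to rt; then ice/dilute HCl
Reagents that add atoms: none
Why: Friedel–Crafts acylation goes para to the methoxy group, the strongest donor on the ring, and the deactivated product is not acylated again.

**Step 3**
Reactants: 3 1-[4-hydroxy-3,5-bis(hydroxymethyl)phenyl]butan-1-one; 6 1-(4-methoxy-3-methylphenyl)butan-1-one (two molecules incorporated)
Product: 7 1-{4-hydroxy-3,5-bis[(5-butanoyl-2-methoxy-3-methylphenyl)methyl]phenyl}butan-1-one
Conditions: 6 (5 equiv, excess recovered), CF3SO3H (0.2 equiv), (CF3)2CHOH, 50 °C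
Reagents that add atoms: none
Why: Acid-catalysed Friedel–Crafts benzylation through the ortho-hydroxybenzyl cation (protonated ortho-quinone methide) of 3, which attacks the only activated C–H of 6 (ortho to OCH3, meta to the ketone); neither 3 nor 7 has an activated free ring carbon, so the reaction should stop at the trimer and ether formation stays reversible.

**Step 4**
Reactants: 7 1-{4-hydroxy-3,5-bis[(5-butanoyl-2-methoxy-3-methylphenyl)methyl]phenyl}butan-1-one
Product: 8 4-butanoyl-2,6-bis[(5-butanoyl-2-methoxy-3-methylphenyl)methyl]phenyl acetate
Conditions: Ac2O, pyridine, 4-(dimethylamino)pyridine (cat.), CH2Cl2, rt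
Reagents that add atoms: acetic anhydride, CC(=O)OC(C)=O
Why: Nucleophile-catalysed O-acetylation of the acidic, di-ortho-substituted phenol masks the one oxygen that the hypervalent iodine oxidant of the next step would otherwise attack.

**Step 5**
Reactants: 8 4-butanoyl-2,6-bis[(5-butanoyl-2-methoxy-3-methylphenyl)methyl]phenyl acetate
Product: 10 4-butanoyl-2,6-bis[(3-butanoyl-2,4-dihydroxy-6-methoxy-5-methylphenyl)methyl]-3,5-dihydroxyphenyl acetate, via hexakis(trifluoroacetate) 9 (not isolated)
Conditions: Pd(OAc)2 (30 mol%), PhI(OCOCF3)2 (9 equiv, in portions), CF3CO2H/(CF3CO)2O (4:1), 60 °C; then H2O/THF, rt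
Reagents that add atoms: [bis(trifluoroacetoxy)iodo]benzene (six molecules each deliver one trifluoroacetoxy group), O=C(OI(OC(=O)C(F)(F)F)c1ccccc1)C(F)(F)F
Why: Proposed new method: each butyryl carbonyl binds electrophilic divalent palladium, a five-membered palladacycle forms by concerted metalation–deprotonation at an ortho C–H, PhI(OCOCF3)2 oxidises it to tetravalent palladium, and C–O reductive elimination releases an aryl trifluoroacetate and divalent palladium, the cycle then repeating at the second ortho C–H of the same ring and on the other two rings. The closest known reaction type is the single ketone-directed ortho C–H hydroxylation of aryl ketones with Pd(OAc)2 or [RuCl2(p-cymene)]2 and PhI(OCOCF3)2 or K2S2O8 in trifluoroacetic acid and its anhydride; a second hydroxylation on one ring and six such events in one molecule have not been shown. No ring is closed and no stereocentre is formed. Site selectivity is secured by the substrate, because the six C–H bonds at C2, C6, C2' and C4' are the only aromatic hydrogens and each lies ortho to a chelating ketone. The step also needs aromatic C–H oxidation to outrun oxidation of the two diarylmethane CH2 groups and of the ketone alpha-CH2 groups, and it needs full conversion. For this the rings are kept electron-poor: every new oxygen stays as its trifluoroacetate until the aqueous work-up hydrolyses 9, and the C4 oxygen stays as its acetate.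

**Step 6**
Reactants: 10 4-butanoyl-2,6-bis[(3-butanoyl-2,4-dihydroxy-6-methoxy-5-methylphenyl)methyl]-3,5-dihydroxyphenyl acetate
Product: 11 1-{2,4,6-trihydroxy-3,5-bis[(3-butanoyl-2,4-dihydroxy-6-methoxy-5-methylphenyl)methyl]phenyl}butan-1-one (CNP0264591.0)
Conditions: K2CO3 (2 equiv), degassed MeOH, 0 °C, Ar; then 1 M HCl to pH 4
Reagents that add atoms: none
Why: Base-mediated transesterification (Zemplén-type methanolysis) cleaves the aryl acetate under conditions that are cold, brief and oxygen-free, so the base-sensitive methylene bridges between the acylphloroglucinol rings should not exchange.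

**Compound list**
1 | 4-hydroxybutyrophenone, 1-(4-hydroxyphenyl)butan-1-one | CCCC(=O)c1ccc(O)cc1 | starting material
2 | formaldehyde (37% aqueous solution) | C=O | starting material
3 | 1-[4-hydroxy-3,5-bis(hydroxymethyl)phenyl]butan-1-one | CCCC(=O)c1cc(CO)c(O)c(CO)c1 | intermediate
4 | 2-methylanisole, 1-methoxy-2-methylbenzene | COc1ccccc1C | starting material
5 | butyryl chloride, butanoyl chloride | CCCC(=O)Cl | starting material
6 | 1-(4-methoxy-3-methylphenyl)butan-1-one | CCCC(=O)c1ccc(OC)c(C)c1 | intermediate
7 | 1-{4-hydroxy-3,5-bis[(5-butanoyl-2-methoxy-3-methylphenyl)methyl]phenyl}butan-1-one | CCCC(=O)c1cc(Cc2cc(C(=O)CCC)cc(C)c2OC)c(O)c(Cc2cc(C(=O)CCC)cc(C)c2OC)c1 | intermediate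
8 | 4-butanoyl-2,6-bis[(5-butanoyl-2-methoxy-3-methylphenyl)methyl]phenyl acetate | CCCC(=O)c1cc(Cc2cc(C(=O)CCC)cc(C)c2OC)c(OC(C)=O)c(Cc2cc(C(=O)CCC)cc(C)c2OC)c1 | intermediate
9 | 4-butanoyl-2,6-bis{[3-butanoyl-6-methoxy-5-methyl-2,4-bis(trifluoroacetoxy)phenyl]methyl}-3,5-bis(trifluoroacetoxy)phenyl acetate | CCCC(=O)c1c(OC(=O)C(F)(F)F)c(Cc2c(OC(=O)C(F)(F)F)c(C(=O)CCC)c(OC(=O)C(F)(F)F)c(C)c2OC)c(OC(C)=O)c(Cc2c(OC(=O)C(F)(F)F)c(C(=O)CCC)c(OC(=O)C(F)(F)F)c(C)c2OC)c1OC(=O)C(F)(F)F | intermediate
10 | 4-butanoyl-2,6-bis[(3-butanoyl-2,4-dihydroxy-6-methoxy-5-methylphenyl)methyl]-3,5-dihydroxyphenyl acetate | CCCC(=O)c1c(O)c(Cc2c(O)c(C(=O)CCC)c(O)c(C)c2OC)c(OC(C)=O)c(Cc2c(O)c(C(=O)CCC)c(O)c(C)c2OC)c1O | intermediate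
11 | 1-{2,4,6-trihydroxy-3,5-bis[(3-butanoyl-2,4-dihydroxy-6-methoxy-5-methylphenyl)methyl]phenyl}butan-1-one (CNP0264591.0) | CCCC(=O)c1c(O)c(Cc2c(O)c(C(=O)CCC)c(O)c(C)c2OC)c(O)c(Cc2c(O)c(C(=O)CCC)c(O)c(C)c2OC)c1O | target

**Total step count:** 6
**Longest linear sequence:** 5 steps (1 → 3 → 7 → 8 → 10 → 11; step 2 supplies the side branch)

**Steps most likely to fail**

1. Step 5. The sequence may stall after the first hydroxylation on a ring, because the ortho-trifluoroacetoxy ketone is twisted and binds palladium less well, and each remaining C–H is flanked by a CH2Ar or CH3 group. The trivalent iodine oxidant may also oxidise the diarylmethane bridges or the ketone alpha-positions, and partly oxygenated rings may degrade. The fallback uses known chemistry and brings the oxygens in with the rings; it sets out from butyryl chloride 5 and formaldehyde 2 and comes back at target 11. Commercial phloroglucinol would be C-acylated with 5 (AlCl3, PhNO2/CH2Cl2) to give 1-(2,4,6-trihydroxyphenyl)butan-1-one F1. Commercial 2-methylphloroglucinol would be acylated in the same way to give 1-(2,4,6-trihydroxy-3-methylphenyl)butan-1-one F2. Mono-O-methylation of F2 with Me2SO4 (1 equiv) and K2CO3 in acetone should go at the hydroxyl para to the ketone, the only one not hydrogen-bonded to the carbonyl, to give 1-(2,6-dihydroxy-4-methoxy-3-methylphenyl)butan-1-one F3. Slow addition of formalin 2 (two molecules per trimer) to F1 and an excess of F3 in dilute aqueous NaOH at 0 °C, the standard formaldehyde coupling of acylphloroglucinols, would then bridge C3 and C5 of F1 to the single free ring carbon of two molecules of F3 and give 11. The homo-coupled by-product of the outer unit would be removed by chromatography.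

2. Step 3. Attack by the acyl-deactivated anisole position, which ends up flanked on both sides, may be too slow, so that the benzylic cation is diverted into ether oligomers or ortho-quinone methide self-condensation. The fallback reverses the roles of the partners; it sets out from ketone 6 and comes back at 7. Blanc chloromethylation of 6 (paraformaldehyde as the source of 2, conc. HCl, ZnCl2, 50 °C) should place the CH2Cl group ortho to the methoxy group and give 1-[3-(chloromethyl)-4-methoxy-5-methylphenyl]butan-1-one F4, which cannot alkylate itself. Friedel–Crafts C-benzylation of both ortho positions of phenol 1 with F4 (2.2 equiv, ZnCl2, 1,2-dichloroethane, 70 °C) would then give 7; any aryl benzyl ether formed first rearranges to carbon under the Lewis acid.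

3. Step 1. The second hydroxymethylation of the acyl-deactivated phenoxide may be incomplete, and aldol addition of formaldehyde at the ketone alpha-carbon or condensation of the hydroxymethyl phenol to diarylmethanes may compete. The fallback brings the two carbons in at the aldehyde oxidation level; it sets out from 1 and comes back at 3. Double Duff formylation of 1 (hexamethylenetetramine, CF3CO2H, reflux; then aq. HCl) would give 5-butanoyl-2-hydroxybenzene-1,3-dicarbaldehyde F5. Chemoselective reduction of the two aldehydes with NaBH4 (1 equiv, EtOH, −20 °C) would then give diol 3, the ketone being the less electrophilic carbonyl.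

**Further compounds**
F1 | step 5 | 1-(2,4,6-trihydroxyphenyl)butan-1-one | CCCC(=O)c1c(O)cc(O)cc1O
F2 | step 5 | 1-(2,4,6-trihydroxy-3-methylphenyl)butan-1-one | CCCC(=O)c1c(O)cc(O)c(C)c1O
F3 | step 5 | 1-(2,6-dihydroxy-4-methoxy-3-methylphenyl)butan-1-one | CCCC(=O)c1c(O)cc(OC)c(C)c1O
F4 | step 3 | 1-[3-(chloromethyl)-4-methoxy-5-methylphenyl]butan-1-one | CCCC(=O)c1cc(C)c(OC)c(CCl)c1
F5 | step 1 | 5-butanoyl-2-hydroxybenzene-1,3-dicarbaldehyde | CCCC(=O)c1cc(C=O)c(O)c(C=O)c1
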